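**Plan**
- Target 10 is 3,3',4,4',5,5'-hexabromo-1H,1'H-2,2'-bipyrrole (achiral). The retrosynthesis first cuts C4–Br and C4'–Br (electrophilic bromination), then trades the four C3–Br and C5–Br bonds for C–O (deoxybromination of a C–C linked bis(pyrrolidine-2,4-dione)).
- Enabling feature: in each pyrrole ring the brominated C3 and C5 flank C4 in the 1,3-relationship of the ketone and lactam carbonyls of a tetramic acid. N1–C2–C2'–N1' is the vicinal diamine backbone of 2,3-diaminosuccinic acid, whose carboxyl carbons become C3 and C3'.
- The ring bonds C3–C4 and C3'–C4' are cut next (two-fold Dieckmann), and last the two amide N1–C5 bonds (malonylation of the diamino diester).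
- Forward: diamino diester, bis-malonamide, both five-membered rings closed at carbon in one operation, decarboxylation, O-to-Br exchange with aromatisation, bromination at C4 and C4'.
- Stereochemistry: the target has none. The two CH centres brought in by meso-2,3-diaminosuccinic acid are spectators and become sp2 on aromatisation.

Key step: step 3

Remark: 3-alkoxycarbonyl tetramic acids epimerise easily next to nitrogen under alkoxide. Compounds 5 to 8 are drawn meso, and any rac diastereomer formed would be carried along, since both centres vanish in step 5. Bipyrrole numbering is used throughout.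

**Step 1**
Reactants: 1 meso-2,3-diaminosuccinic acid
Product: 2 dimethyl meso-2,3-diaminosuccinate dihydrochloride
Conditions: SOCl2 (4 equiv), MeOH, 0 °C then reflux
Reagents that add atoms: methanol, CO; thionyl chloride, O=S(Cl)Cl (source of the chloride of the salt)
Why: Fischer esterification under HCl generated in the flask from SOCl2 and MeOH should give the diester with the amines masked as ammonium salts and the two CH centres untouched.

**Step 2**
Reactants: 2 dimethyl meso-2,3-diaminosuccinate dihydrochloride; 3 methyl 3-chloro-3-oxopropanoate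
Product: 4 dimethyl meso-2,3-bis[(3-methoxy-3-oxopropanoyl)amino]succinate
Conditions: 3 (2.2 equiv), Et3N (4.4 equiv), CH2Cl2, 0 °C to rt
Reagents that add atoms: none
Why: N-acylation of the liberated primary amines by the acid chloride (amide formation) should be fast and clean at both nitrogens, the all-methyl ester set making any later transesterification invisible.

**Step 3**
Reactants: 4 dimethyl meso-2,3-bis[(3-methoxy-3-oxopropanoyl)amino]succinate
Product: 5 dimethyl meso-3,3'-dihydroxy-5,5'-dioxo-2,2',5,5'-tetrahydro-1H,1'H-[2,2'-bipyrrole]-4,4'-dicarboxylate (bis-tetramic acid in its enol form)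
Conditions: NaOMe (3 equiv), MeOH, reflux; then 1 M HCl, 0 °C
Reagents that add atoms: none
Why: Methoxide removes a proton from each malonamide CH2, by far the most acidic C–H of 4, and each carbanion adds to the ester carbonyl carried by the α-carbon of its own nitrogen; collapse of the tetrahedral intermediate with loss of methoxide forms C3–C4 and C3'–C4', and immediate deprotonation of each new tricarbonyl methine makes the closures irreversible. The closest known reaction is the Lacey–Dieckmann cyclisation of N-malonyl α-amino esters to 3-alkoxycarbonyl tetramic acids, run here in both directions in one flask. Ring A and ring B each close in the 5-exo-trig mode (malonyl carbon, amide carbon, nitrogen, α-carbon, ester carbon). No stereocentre is created; the two inherited CH centres may epimerise, which is without consequence. The selectivity required is closure onto the proximal ester instead of 6-exo-trig closure onto the distal one: the shorter tether favours the five-membered ring kinetically, as in aspartate-derived cases, and once the first ring exists its ester has become an enolate, so the second carbanion finds only the ester on its own α-carbon. Competing E1cB loss of an amide from the succinate backbone is held back because the α-C–H is far less acidic than the malonamide CH2 and the product leaves the equilibrium as its dianion.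

**Step 4**
Reactants: 5 dimethyl meso-3,3'-dihydroxy-5,5'-dioxo-2,2',5,5'-tetrahydro-1H,1'H-[2,2'-bipyrrole]-4,4'-dicarboxylate
Product: 7 meso-[2,2'-bipyrrolidine]-3,3',5,5'-tetrone (bis-tetramic acid), via meso-bis(3-carboxytetramic acid) 6 (not isolated)
Conditions: MeCN–H2O (20:1), reflux
Reagents that add atoms: none
Why: Hydrolytic dealkoxycarbonylation of a β-keto ester, the usual way to strip the 3-ester from Lacey–Dieckmann products, should cleave both esters and let the β-keto acid 6 lose CO2 through a cyclic transition state; 7 is used at once.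

**Step 5**
Reactants: 7 meso-[2,2'-bipyrrolidine]-3,3',5,5'-tetrone
Product: 9 3,3',5,5'-tetrabromo-1H,1'H-2,2'-bipyrrole, via meso-bis(4-bromo-3-pyrrolin-2-one) 8 (not isolated)
Conditions: POBr3 (6 equiv), MeCN, 80 °C; then ice-water
Reagents that add atoms: phosphorus oxybromide, O=P(Br)(Br)Br
Why: Deoxybromination with POBr3 (O-phosphorylation, then addition–elimination by bromide) should act first at the vinylogous acid oxygens on C3 and C3' to give 8 and then at the lactam carbonyls, after which loss of the C2–H and C2'–H protons aromatises both rings; both exchanges are known for tetramic acids and for 3-pyrrolin-2-ones.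

**Step 6**
Reactants: 9 3,3',5,5'-tetrabromo-1H,1'H-2,2'-bipyrrole
Product: 10 3,3',4,4',5,5'-hexabromo-1H,1'H-2,2'-bipyrrole
Conditions: NBS (2.1 equiv), THF, −78 to 0 °C, dark
Reagents that add atoms: N-bromosuccinimide, O=C1CCC(=O)N1Br
Why: Electrophilic aromatic bromination of a pyrrole should take place at C4 and C4', the only unsubstituted ring carbons, and the low temperature and exact stoichiometry guard against N-bromination and oxidative coupling.

**Compound list**
1 | meso-2,3-diaminosuccinic acid, (2R,3S) | N[C@@H](C(=O)O)[C@H](N)C(=O)O | starting material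
2 | dimethyl meso-2,3-diaminosuccinate dihydrochloride | Cl.Cl.N[C@@H](C(=O)OC)[C@H](N)C(=O)OC | intermediate
3 | methyl 3-chloro-3-oxopropanoate | COC(=O)CC(Cl)=O | starting material
4 | dimethyl meso-2,3-bis[(3-methoxy-3-oxopropanoyl)amino]succinate | COC(=O)CC(=O)N[C@@H](C(=O)OC)[C@H](NC(=O)CC(=O)OC)C(=O)OC | intermediate
5 | dimethyl meso-3,3'-dihydroxy-5,5'-dioxo-2,2',5,5'-tetrahydro-1H,1'H-[2,2'-bipyrrole]-4,4'-dicarboxylate | COC(=O)C1=C(O)[C@@H](NC1=O)[C@H]1NC(=O)C(C(=O)OC)=C1O | intermediate
6 | meso-3,3'-dihydroxy-5,5'-dioxo-2,2',5,5'-tetrahydro-1H,1'H-[2,2'-bipyrrole]-4,4'-dicarboxylic acid (not isolated) | OC(=O)C1=C(O)[C@@H](NC1=O)[C@H]1NC(=O)C(C(=O)O)=C1O | intermediate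
7 | meso-[2,2'-bipyrrolidine]-3,3',5,5'-tetrone (keto tautomer drawn) | O=C1CC(=O)[C@@H](N1)[C@H]1NC(=O)CC1=O | intermediate
8 | meso-3,3'-dibromo-1,1',2,2'-tetrahydro-5H,5'H-[2,2'-bipyrrole]-5,5'-dione (not isolated) | O=C1C=C(Br)[C@@H](N1)[C@H]1NC(=O)C=C1Br | intermediate
9 | 3,3',5,5'-tetrabromo-1H,1'H-2,2'-bipyrrole | Brc1cc(Br)c([nH]1)-c1[nH]c(Br)cc1Br | intermediate
10 | 3,3',4,4',5,5'-hexabromo-1H,1'H-2,2'-bipyrrole | Brc1[nH]c(-c2[nH]c(Br)c(Br)c2Br)c(Br)c1Br | target

**Step count**
Total steps: 6. Longest linear sequence: 6 steps (1 to 10 through 2, 4, 5, 7 and 9).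

**Steps most likely to fail**

Step 5. The exchange may stop at the lactam carbonyls, the α-bromopyrrole may polymerise under the HBr that builds up, or the C4 methylene may condense with an activated carbonyl. The fallback sets out from 7 and exchanges only the vinylogous acid oxygens, with (COBr)2 and DMF in CH2Cl2 at 0 °C (Vilsmeier-type bromination), so that 8 is isolated. The lactams of 8 are then reduced instead of exchanged: i-Bu2AlH in CH2Cl2 at −78 to 0 °C should give hemiaminals that lose water to 3,3'-dibromo-1H,1'H-2,2'-bipyrrole F1. Bromination of F1 at its four open positions with NBS (4 equiv) in THF at −78 °C to rt comes back to the route at 10.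

Step 3. The first carbanion may close the six-membered ring onto the distal ester, or methoxide may trigger E1cB loss of a malonamide from the succinate backbone. The fallback sets out from 1 and builds each ring through nitrogen under neutral conditions. Boc2O and NaOH in dioxane–water should give meso-2,3-bis[(tert-butoxycarbonyl)amino]succinic acid F2. Condensation of F2 with Meldrum's acid (EDC hydrochloride, DMAP, CH2Cl2) should give the bis(acyl Meldrum's acid) adduct F3. Heating F3 in EtOAc at reflux should release two acylketenes that are trapped by their carbamate nitrogens, giving di-tert-butyl meso-3,3',5,5'-tetraoxo-[2,2'-bipyrrolidine]-1,1'-dicarboxylate F4. Removal of the Boc groups with CF3CO2H in CH2Cl2 comes back to the route at 7.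

Step 4. The C4-unsubstituted bis-tetramic acid may undergo aldol-type self-condensation during the hot decarboxylation, or the second ester may be lost incompletely. The fallback sets out from 5 and keeps the ester through the aromatisation. POBr3 in MeCN at 80 °C applied to 5 should give dimethyl 3,3',5,5'-tetrabromo-1H,1'H-[2,2'-bipyrrole]-4,4'-dicarboxylate F5. Saponification with LiOH in THF–water should give 3,3',5,5'-tetrabromo-1H,1'H-[2,2'-bipyrrole]-4,4'-dicarboxylic acid F6. Ipso-bromodecarboxylation of F6 with NBS (2.2 equiv) and NaHCO3 in DMF comes back to the route at 10.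

**Further compounds**
F1 | step 5 | 3,3'-dibromo-1H,1'H-2,2'-bipyrrole | Brc1cc[nH]c1-c1[nH]ccc1Br
F2 | step 3 | meso-2,3-bis[(tert-butoxycarbonyl)amino]succinic acid | CC(C)(C)OC(=O)N[C@@H](C(=O)O)[C@H](NC(=O)OC(C)(C)C)C(=O)O
F3 | step 3 | meso-di-tert-butyl [1,2-bis[(2,2-dimethyl-4,6-dioxo-1,3-dioxan-5-ylidene)(hydroxy)methyl]ethane-1,2-diyl]dicarbamate | CC(C)(C)OC(=O)N[C@@H](C(O)=C1C(=O)OC(C)(C)OC1=O)[C@H](NC(=O)OC(C)(C)C)C(O)=C1C(=O)OC(C)(C)OC1=O
F4 | step 3 | di-tert-butyl meso-3,3',5,5'-tetraoxo-[2,2'-bipyrrolidine]-1,1'-dicarboxylate | CC(C)(C)OC(=O)N1C(=O)CC(=O)[C@@H]1[C@@H]1C(=O)CC(=O)N1C(=O)OC(C)(C)C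
F5 | step 4 | dimethyl 3,3',5,5'-tetrabromo-1H,1'H-[2,2'-bipyrrole]-4,4'-dicarboxylate | COC(=O)c1c(Br)[nH]c(c1Br)-c1[nH]c(Br)c(C(=O)OC)c1Br
F6 | step 4 | 3,3',5,5'-tetrabromo-1H,1'H-[2,2'-bipyrrole]-4,4'-dicarboxylic acid | OC(=O)c1c(Br)[nH]c(c1Br)-c1[nH]c(Br)c(C(=O)O)c1Br
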